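Retrosynthesis: cut the central =CH–CH= single bond of the tetraene (Suzuki–Miyaura), the C(sp)–C(sp2) bond on the chain side of the triple bond (Sonogashira), the bond from the butenolide α-carbon to the vinyl group of the epoxide ring (Suzuki–Miyaura), the two ring bonds at the ylidene-bearing γ-carbon of the butenolide (tandem Sonogashira/lactonisation), and, in the alkynylcyclohexene ring, the bond between the C(CH3)2 carbon and the alkyne-bearing ring carbon.
Forward: the cyclohexane of the epoxide ring is bought; the epoxide is closed first (step 5), the butenolide second (step 9) and the alkynylcyclohexene ring last (step 18), from an open chain; the chain is then extended at the alkyne (step 21) and the two halves are joined in the middle (step 25).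
Enabling feature: the alkynylcyclohexene is a cyclogeranyl ring. Its quaternary C(CH3)2 carbon is bonded to the alkyne-bearing carbon of a tetrasubstituted ring C=C whose other carbon carries CH3. A tertiary cation at the C(CH3)2 carbon can therefore be captured by an open-chain methyl-substituted enyne double bond, and loss of the proton next to the alkyne gives the ring alkene in conjugation with the triple bond.
Stereochemistry: the carbinol of the alkynylcyclohexene ring is bought with (S)-epichlorohydrin and is not a reaction site in the ring closure; the carbinol of the epoxide ring comes from (4R,6R)-4-hydroxy-2,2,6-trimethylcyclohexanone; both epoxide carbons are set by a Sharpless epoxidation.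
Geometry: the (Z)-ylidene comes from anti addition of carboxylate and hydrogen across a triple bond; the E double bonds come from carboalumination, an (E)-enol triflate and Takai-type olefinations, and are carried through the couplings with retention.

Key step: step 18

Remark: compounds 1, 10, 12, 18 and 30 are taken as purchasable; the two hydroxyl groups of the target are set free at different stages (steps 19 and 26).

Step 1
Reactants: 1 (4R,6R)-4-hydroxy-2,2,6-trimethylcyclohexan-1-one
Product: 2 (4R,6R)-4-{[tert-butyl(dimethyl)silyl]oxy}-2,2,6-trimethylcyclohexan-1-one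
Conditions: TBSCl, imidazole, DMF, 23 °C
Reagents that add atoms: tert-butyldimethylsilyl chloride, CC(C)(C)[Si](C)(C)Cl
Why: Imidazole-promoted silylation of the secondary alcohol (silyl ether protection) masks the hydroxyl for the base, hydride and oxidation steps that follow and touches no stereocentre.

Step 2
Reactants: 2 (4R,6R)-4-{[tert-butyl(dimethyl)silyl]oxy}-2,2,6-trimethylcyclohexan-1-one
Product: 4 (4R)-4-{[tert-butyl(dimethyl)silyl]oxy}-2,6,6-trimethylcyclohex-1-en-1-yl trifluoromethanesulfonate, via lithium enolate 3 (not isolated)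
Conditions: LiN(iPr)2, THF, −78 °C; then PhNTf2, −78 → 0 °C
Reagents that add atoms: N-phenylbis(trifluoromethanesulfonimide), FC(F)(F)S(=O)(=O)N(c1ccccc1)S(=O)(=O)C(F)(F)F
Why: The ketone can enolise only toward the methyl-bearing carbon, so deprotonation and O-sulfonylation of enolate 3 (enol triflate formation) can give only the tetrasubstituted enol triflate, at the cost of a stereocentre that the target does not contain.

Step 3
Reactants: 4 (4R)-4-{[tert-butyl(dimethyl)silyl]oxy}-2,6,6-trimethylcyclohex-1-en-1-yl trifluoromethanesulfonate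
Product: 5 methyl (4R)-4-{[tert-butyl(dimethyl)silyl]oxy}-2,6,6-trimethylcyclohex-1-ene-1-carboxylate
Conditions: Pd(OAc)2 (5 mol %), PPh3, CO (1 atm), Et3N, MeOH/DMF, 60 °C
Reagents that add atoms: carbon monoxide, [C-]#[O+]; methanol, CO
Why: Palladium-catalysed alkoxycarbonylation of an enol triflate (oxidative addition, CO insertion, methanolysis) puts the missing carbon on the hindered ring carbon without touching the silyl ether.

Step 4
Reactants: 5 methyl (4R)-4-{[tert-butyl(dimethyl)silyl]oxy}-2,6,6-trimethylcyclohex-1-ene-1-carboxylate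
Product: 6 [(4R)-4-{[tert-butyl(dimethyl)silyl]oxy}-2,6,6-trimethylcyclohex-1-en-1-yl]methanol
Conditions: iBu2AlH, CH2Cl2, −78 → 0 °C; KNaC4H4O6 (aq) work-up
Reagents that add atoms: none
Why: 1,2-Reduction of the unsaturated ester by the aluminium hydride (ester reduction) gives the allylic alcohol that the titanium epoxidation catalyst needs as its anchor.

Step 5
Reactants: 6 [(4R)-4-{[tert-butyl(dimethyl)silyl]oxy}-2,6,6-trimethylcyclohex-1-en-1-yl]methanol
Product: 7 [(1R,4S,6R)-4-{[tert-butyl(dimethyl)silyl]oxy}-2,2,6-trimethyl-7-oxabicyclo[4.1.0]heptan-1-yl]methanol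
Conditions: Ti(OiPr)4 (20 mol %), D-(−)-diethyl tartrate (24 mol %), tBuOOH, 4 Å molecular sieves, CH2Cl2, −20 °C
Reagents that add atoms: tert-butyl hydroperoxide, CC(C)(C)OO
Why: Sharpless asymmetric epoxidation: the titanium tartrate complex bound to the allylic hydroxyl delivers oxygen to one face of the tetrasubstituted alkene, and with D-(−)-diethyl tartrate this should be the face opposite to the silyloxy group, which sets both epoxide carbons (reagent control, expected to be reinforced by the hindrance of the silyloxy-bearing face).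

Step 6
Reactants: 7 [(1R,4S,6R)-4-{[tert-butyl(dimethyl)silyl]oxy}-2,2,6-trimethyl-7-oxabicyclo[4.1.0]heptan-1-yl]methanol
Product: 8 (1S,4S,6R)-4-{[tert-butyl(dimethyl)silyl]oxy}-2,2,6-trimethyl-7-oxabicyclo[4.1.0]heptane-1-carbaldehyde
Conditions: Pr4N[RuO4] (5 mol %), N-methylmorpholine N-oxide, 4 Å molecular sieves, CH2Cl2, 23 °C
Reagents that add atoms: none
Why: Ley oxidation with catalytic perruthenate is neutral and mild, so the primary alcohol should be taken to the aldehyde without opening the epoxide, and the aldehyde has no α-hydrogen to epimerise.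

Step 7
Reactants: 8 (1S,4S,6R)-4-{[tert-butyl(dimethyl)silyl]oxy}-2,2,6-trimethyl-7-oxabicyclo[4.1.0]heptane-1-carbaldehyde
Product: 9 2-{(E)-2-[(1S,4S,6R)-4-{[tert-butyl(dimethyl)silyl]oxy}-2,2,6-trimethyl-7-oxabicyclo[4.1.0]heptan-1-yl]ethenyl}-4,4,5,5-tetramethyl-1,3,2-dioxaborolane
Conditions: CrCl2, Cl2CHB(pin), LiI, THF, 23 °C
Reagents that add atoms: 2-(dichloromethyl)-4,4,5,5-tetramethyl-1,3,2-dioxaborolane, ClC(Cl)B1OC(C)(C)C(C)(C)O1
Why: Takai–Utimoto olefination: the gem-dichromium reagent formed from CrCl2 and the dichloromethylboronate adds to the aldehyde and eliminates anti to give the (E)-alkenylboronate, under conditions that should leave epoxide and silyl ether alone.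

Step 8
Reactants: 10 prop-2-ynoic acid
Product: 11 (2E)-2,3-dibromoprop-2-enoic acid
Conditions: Br2, CH2Cl2, 0 → 23 °C, dark
Reagents that add atoms: bromine, BrBr
Why: Electrophilic anti addition of bromine across the triple bond (alkyne bromination) gives the (E)-dibromide in which the β-bromine is cis to the carboxyl group, as the lactonisation in step 9 requires.

Step 9
Reactants: 11 (2E)-2,3-dibromoprop-2-enoic acid; 12 (2E)-3-methylpent-2-en-4-yn-1-ol
Product: 14 (5Z)-3-bromo-5-[(2E)-4-hydroxy-2-methylbut-2-en-1-ylidene]furan-2(5H)-one, via enynoic acid 13 (not isolated)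
Conditions: Pd(PPh3)4 (5 mol %), CuI (10 mol %), Et3N, MeCN, 23 °C
Reagents that add atoms: none
Why: Tandem Sonogashira coupling and lactonisation: zerovalent palladium inserts into the more electron-poor β-C–Br bond, the alkyne is coupled to give acid 13, and its carboxylate then adds 5-exo-dig and anti across the metal-activated triple bond, which closes the butenolide and sets the (Z)-ylidene while the α-bromine stays for step 10.

Step 10
Reactants: 9 2-{(E)-2-[(1S,4S,6R)-4-{[tert-butyl(dimethyl)silyl]oxy}-2,2,6-trimethyl-7-oxabicyclo[4.1.0]heptan-1-yl]ethenyl}-4,4,5,5-tetramethyl-1,3,2-dioxaborolane; 14 (5Z)-3-bromo-5-[(2E)-4-hydroxy-2-methylbut-2-en-1-ylidene]furan-2(5H)-one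
Product: 15 (5Z)-3-{(E)-2-[(1S,4S,6R)-4-{[tert-butyl(dimethyl)silyl]oxy}-2,2,6-trimethyl-7-oxabicyclo[4.1.0]heptan-1-yl]ethenyl}-5-[(2E)-4-hydroxy-2-methylbut-2-en-1-ylidene]furan-2(5H)-one
Conditions: Pd(OAc)2 (5 mol %), SPhos (10 mol %), K3PO4 (aq), THF, 23 °C
Reagents that add atoms: none
Why: Suzuki–Miyaura coupling of the α-bromobutenolide, an activated alkenyl bromide, with the (E)-alkenylboronate proceeds with retention at both partners under a mild phosphate base that lactone and epoxide should tolerate.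

Step 11
Reactants: 15 (5Z)-3-{(E)-2-[(1S,4S,6R)-4-{[tert-butyl(dimethyl)silyl]oxy}-2,2,6-trimethyl-7-oxabicyclo[4.1.0]heptan-1-yl]ethenyl}-5-[(2E)-4-hydroxy-2-methylbut-2-en-1-ylidene]furan-2(5H)-one
Product: 16 (2E,4Z)-4-{4-[(E)-2-[(1S,4S,6R)-4-{[tert-butyl(dimethyl)silyl]oxy}-2,2,6-trimethyl-7-oxabicyclo[4.1.0]heptan-1-yl]ethenyl]-5-oxofuran-2(5H)-ylidene}-3-methylbut-2-enal
Conditions: MnO2, CH2Cl2, 23 °C
Reagents that add atoms: none
Why: MnO2 oxidises only the allylic primary alcohol (allylic oxidation) and should leave lactone, epoxide and silyl ether unchanged.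

Step 12
Reactants: 16 (2E,4Z)-4-{4-[(E)-2-[(1S,4S,6R)-4-{[tert-butyl(dimethyl)silyl]oxy}-2,2,6-trimethyl-7-oxabicyclo[4.1.0]heptan-1-yl]ethenyl]-5-oxofuran-2(5H)-ylidene}-3-methylbut-2-enal
Product: 17 (5Z)-3-{(E)-2-[(1S,4S,6R)-4-{[tert-butyl(dimethyl)silyl]oxy}-2,2,6-trimethyl-7-oxabicyclo[4.1.0]heptan-1-yl]ethenyl}-5-[(2E,4E)-5-iodo-2-methylpenta-2,4-dien-1-ylidene]furan-2(5H)-one
Conditions: CrCl2, CHI3, THF, 0 °C, dark
Reagents that add atoms: iodoform, IC(I)I
Why: Takai olefination: the gem-dichromium species from CHI3 and CrCl2 adds to the aldehyde and eliminates anti to the (E)-alkenyl iodide, and CrCl2 is not expected to reduce the lactone or the epoxide.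

Step 13
Reactants: 18 (2S)-2-(chloromethyl)oxirane
Product: 19 (2S)-1-chloro-4-methylpent-4-en-2-ol
Conditions: CH2=C(CH3)MgBr, CuI (10 mol %), THF, −40 → 0 °C; NH4Cl (aq) work-up
Reagents that add atoms: isopropenylmagnesium bromide, CC(=C)[Mg]Br
Why: Copper-catalysed Grignard opening of the epoxide at its CH2 carbon (SN2 epoxide opening) leaves the stereocentre untouched and keeps the chloride for the second epoxide.

Step 14
Reactants: 19 (2S)-1-chloro-4-methylpent-4-en-2-ol
Product: 21 (4S)-2-methylhept-1-en-6-yn-4-ol, via epoxide 20 (not isolated)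
Conditions: LiC≡CH·H2N(CH2)2NH2 (3 equiv), DMSO, 0 → 23 °C
Reagents that add atoms: lithium acetylide (ethylenediamine complex), [Li]C#C
Why: The first equivalent of acetylide deprotonates the alcohol, the alkoxide closes epoxide 20 through oxygen, and a second equivalent opens it at the CH2 carbon (epoxide alkynylation), so the carbinol stereocentre is never a reaction site.

Step 15
Reactants: 21 (4S)-2-methylhept-1-en-6-yn-4-ol
Product: 22 tert-butyl{[(4S)-2-methylhept-1-en-6-yn-4-yl]oxy}diphenylsilane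
Conditions: TBDPSCl, imidazole, DMF, 23 °C
Reagents that add atoms: tert-butyl(chloro)diphenylsilane, CC(C)(C)[Si](Cl)(c1ccccc1)c1ccccc1
Why: Silylation of the secondary alcohol as the tert-butyldiphenylsilyl ether (silyl ether protection) gives a group that should tolerate Me3Al and the strong acid of step 18.

Step 16
Reactants: 22 tert-butyl{[(4S)-2-methylhept-1-en-6-yn-4-yl]oxy}diphenylsilane
Product: 24 tert-butyl{[(1E,4S)-1-iodo-2,6-dimethylhepta-1,6-dien-4-yl]oxy}diphenylsilane, via alkenylalane 23 (not isolated)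
Conditions: Me3Al, Cp2ZrCl2 (25 mol %), CH2Cl2, 0 → 23 °C; then I2, THF, −30 °C
Reagents that add atoms: trimethylaluminium, C[Al](C)C; iodine, II
Why: Negishi carboalumination: zirconium-catalysed syn addition of methyl and aluminium across the terminal alkyne places methyl on the internal carbon to give alane 23, and iodinolysis with retention gives the (E)-alkenyl iodide, while the 1,1-disubstituted alkene is inert to methylalumination.

Step 17
Reactants: 24 tert-butyl{[(1E,4S)-1-iodo-2,6-dimethylhepta-1,6-dien-4-yl]oxy}diphenylsilane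
Product: 25 tert-butyl{[(3E,6S)-4,8-dimethyl-1-(trimethylsilyl)nona-3,8-dien-1-yn-6-yl]oxy}diphenylsilane
Conditions: PdCl2(PPh3)2 (3 mol %), CuI (6 mol %), ethynyl(trimethyl)silane, iPr2NH, THF, 23 °C
Reagents that add atoms: ethynyl(trimethyl)silane, C#C[Si](C)(C)C
Why: Sonogashira coupling of the alkenyl iodide with the silylacetylene proceeds with retention of the double-bond geometry and installs the triple bond of the target.

Step 18
Reactants: 25 tert-butyl{[(3E,6S)-4,8-dimethyl-1-(trimethylsilyl)nona-3,8-dien-1-yn-6-yl]oxy}diphenylsilane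
Product: 28 tert-butyl{[(1R)-3,5,5-trimethyl-4-[(trimethylsilyl)ethynyl]cyclohex-3-en-1-yl]oxy}diphenylsilane, via tertiary cation 26 (not isolated), via ring cation 27 (not isolated)
Conditions: TfOH (20 mol %), (CF3)2CHOH/CH2Cl2 (1:4), −20 → 0 °C
Reagents that add atoms: none
Why: TfOH should protonate the 1,1-disubstituted alkene of 25 in the Markovnikov sense, since it is the more basic, unconjugated double bond, to give tertiary cation 26; the enyne double bond then attacks it through its CH carbon in a chair-like 6-endo-trig closure, which forms the bond between the C(CH3)2 carbon and the alkyne-bearing carbon and leaves tertiary ring cation 27. Loss of the propargylic proton from 27 gives the tetrasubstituted ring alkene conjugated with the triple bond, and isomers formed by proton loss toward the ring CH2 or the methyl group should be re-protonated under the acidic conditions and drain to this most stable alkene. The closest known reaction type is the acid-mediated cation–olefin cyclisation of 1,5-dienes to cyclogeranyl rings, as in pseudoionone to β-ionone. No new stereocentre is formed, because the quaternary carbon carries two methyl groups and the alkyne-bearing carbon ends as sp2, while the silyloxy carbinol lies β to both cationic centres and has no pathway to epimerise, so the configuration bought with (S)-epichlorohydrin is carried into the ring. The selectivities needed are initiation at the 1,1-disubstituted alkene (secured by conjugation of the other alkene to the alkyne), attack through the CH carbon (secured by the tertiary cation and six-membered ring that result) and proton loss next to the alkyne (secured by conjugation); the tert-butyldiphenylsilyl ether is chosen because it should tolerate catalytic strong acid at low temperature and, unlike an ester, cannot bridge to the cations.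

Step 19
Reactants: 28 tert-butyl{[(1R)-3,5,5-trimethyl-4-[(trimethylsilyl)ethynyl]cyclohex-3-en-1-yl]oxy}diphenylsilane
Product: 29 (1R)-4-ethynyl-3,5,5-trimethylcyclohex-3-en-1-ol
Conditions: Bu4NF (3 equiv), THF, 23 °C
Reagents that add atoms: none
Why: Fluoride cleaves the C(sp)–Si bond and the silyl ether in one operation (desilylation) and touches neither the enyne nor the stereocentre.

Step 20
Reactants: 30 ethyl 3-oxobutanoate
Product: 32 ethyl (2E)-3-{[(trifluoromethyl)sulfonyl]oxy}but-2-enoate, via ammonium enolate 31 (not isolated)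
Conditions: Me4NOH (aq), Tf2O, hexanes, 5 → 23 °C
Reagents that add atoms: trifluoromethanesulfonic anhydride, FC(F)(F)S(=O)(=O)OS(=O)(=O)C(F)(F)F
Why: Enol triflate formation: with the non-chelating tetramethylammonium counter-ion enolate 31 should adopt the E geometry, and O-triflation fixes it as the (E)-enol triflate.

Step 21
Reactants: 29 (1R)-4-ethynyl-3,5,5-trimethylcyclohex-3-en-1-ol; 32 ethyl (2E)-3-{[(trifluoromethyl)sulfonyl]oxy}but-2-enoate
Product: 33 ethyl (2E)-5-[(4R)-4-hydroxy-2,6,6-trimethylcyclohex-1-en-1-yl]-3-methylpent-2-en-4-ynoate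
Conditions: PdCl2(PPh3)2 (3 mol %), CuI (6 mol %), Et3N, DMF, 23 °C
Reagents that add atoms: none
Why: Sonogashira coupling of the terminal alkyne with the β-triflyloxy enoate, an activated alkenyl electrophile, proceeds with retention and gives the E-configured enynoate, and the free hydroxyl does not interfere.

Step 22
Reactants: 33 ethyl (2E)-5-[(4R)-4-hydroxy-2,6,6-trimethylcyclohex-1-en-1-yl]-3-methylpent-2-en-4-ynoate
Product: 34 (1R)-4-[(3E)-5-hydroxy-3-methylpent-3-en-1-yn-1-yl]-3,5,5-trimethylcyclohex-3-en-1-ol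
Conditions: iBu2AlH (3.5 equiv), CH2Cl2, −78 °C; KNaC4H4O6 (aq) work-up
Reagents that add atoms: none
Why: Excess aluminium hydride reduces the conjugated ester in the 1,2-sense to the allylic alcohol (ester reduction) after the free hydroxyl has consumed one equivalent.

Step 23
Reactants: 34 (1R)-4-[(3E)-5-hydroxy-3-methylpent-3-en-1-yn-1-yl]-3,5,5-trimethylcyclohex-3-en-1-ol
Product: 35 (2E)-5-[(4R)-4-hydroxy-2,6,6-trimethylcyclohex-1-en-1-yl]-3-methylpent-2-en-4-ynal
Conditions: MnO2, CH2Cl2, 23 °C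
Reagents that add atoms: none
Why: MnO2 oxidises the allylic primary alcohol selectively (allylic oxidation), and the secondary ring alcohol, which is not allylic, should be left.

Step 24
Reactants: 35 (2E)-5-[(4R)-4-hydroxy-2,6,6-trimethylcyclohex-1-en-1-yl]-3-methylpent-2-en-4-ynal
Product: 36 (1R)-3,5,5-trimethyl-4-[(3E,5E)-3-methyl-6-(4,4,5,5-tetramethyl-1,3,2-dioxaborolan-2-yl)hexa-3,5-dien-1-yn-1-yl]cyclohex-3-en-1-ol
Conditions: CrCl2, Cl2CHB(pin), LiI, THF, 23 °C
Reagents that add atoms: 2-(dichloromethyl)-4,4,5,5-tetramethyl-1,3,2-dioxaborolane, ClC(Cl)B1OC(C)(C)C(C)(C)O1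
Why: Takai–Utimoto olefination of the enynal gives the (E)-dienylboronate by anti elimination from the gem-dichromium adduct, and the free hydroxyl and the triple bond should be tolerated by CrCl2.

Step 25
Reactants: 17 (5Z)-3-{(E)-2-[(1S,4S,6R)-4-{[tert-butyl(dimethyl)silyl]oxy}-2,2,6-trimethyl-7-oxabicyclo[4.1.0]heptan-1-yl]ethenyl}-5-[(2E,4E)-5-iodo-2-methylpenta-2,4-dien-1-ylidene]furan-2(5H)-one; 36 (1R)-3,5,5-trimethyl-4-[(3E,5E)-3-methyl-6-(4,4,5,5-tetramethyl-1,3,2-dioxaborolan-2-yl)hexa-3,5-dien-1-yn-1-yl]cyclohex-3-en-1-ol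
Product: 37 (5Z)-3-{(E)-2-[(1S,4S,6R)-4-{[tert-butyl(dimethyl)silyl]oxy}-2,2,6-trimethyl-7-oxabicyclo[4.1.0]heptan-1-yl]ethenyl}-5-[(2E,4E,6E,8E)-11-[(4R)-4-hydroxy-2,6,6-trimethylcyclohex-1-en-1-yl]-2,9-dimethylundeca-2,4,6,8-tetraen-10-yn-1-ylidene]furan-2(5H)-one
Conditions: Pd(OAc)2 (10 mol %), SPhos (20 mol %), K3PO4 (aq), THF, 23 °C, dark
Reagents that add atoms: none
Why: Suzuki–Miyaura coupling of the alkenyl iodide with the alkenylboronate joins the two halves at a single bond between two E double bonds with retention at both carbons, under mild base, at room temperature and in the dark.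

Step 26
Reactants: 37 (5Z)-3-{(E)-2-[(1S,4S,6R)-4-{[tert-butyl(dimethyl)silyl]oxy}-2,2,6-trimethyl-7-oxabicyclo[4.1.0]heptan-1-yl]ethenyl}-5-[(2E,4E,6E,8E)-11-[(4R)-4-hydroxy-2,6,6-trimethylcyclohex-1-en-1-yl]-2,9-dimethylundeca-2,4,6,8-tetraen-10-yn-1-ylidene]furan-2(5H)-one
Product: 38 (5Z)-3-{(E)-2-[(1S,4S,6R)-4-hydroxy-2,2,6-trimethyl-7-oxabicyclo[4.1.0]heptan-1-yl]ethenyl}-5-[(2E,4E,6E,8E)-11-[(4R)-4-hydroxy-2,6,6-trimethylcyclohex-1-en-1-yl]-2,9-dimethylundeca-2,4,6,8-tetraen-10-yn-1-ylidene]furan-2(5H)-one (target, CNP0180336.1)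
Conditions: Bu4NF, AcOH (1:1), THF, 0 → 23 °C, dark
Reagents that add atoms: none
Why: Fluoride buffered with acetic acid removes the last silyl ether (desilylation) and should open neither the butenolide nor the acid-sensitive vinyl epoxide.

Compound list
1 | (4R,6R)-4-hydroxy-2,2,6-trimethylcyclohexan-1-one | CC1(C)C[C@H](O)C[C@@H](C)C1=O | starting material
2 | (4R,6R)-4-{[tert-butyl(dimethyl)silyl]oxy}-2,2,6-trimethylcyclohexan-1-one | CC1(C)C[C@H](O[Si](C)(C)C(C)(C)C)C[C@@H](C)C1=O | intermediate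
3 | lithium (4R)-4-{[tert-butyl(dimethyl)silyl]oxy}-2,6,6-trimethylcyclohex-1-en-1-olate | [Li+].CC1=C([O-])C(C)(C)C[C@H](O[Si](C)(C)C(C)(C)C)C1 | intermediate (not isolated)
4 | (4R)-4-{[tert-butyl(dimethyl)silyl]oxy}-2,6,6-trimethylcyclohex-1-en-1-yl trifluoromethanesulfonate | CC1=C(OS(=O)(=O)C(F)(F)F)C(C)(C)C[C@H](O[Si](C)(C)C(C)(C)C)C1 | intermediate
5 | methyl (4R)-4-{[tert-butyl(dimethyl)silyl]oxy}-2,6,6-trimethylcyclohex-1-ene-1-carboxylate | CC1=C(C(=O)OC)C(C)(C)C[C@H](O[Si](C)(C)C(C)(C)C)C1 | intermediate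
6 | [(4R)-4-{[tert-butyl(dimethyl)silyl]oxy}-2,6,6-trimethylcyclohex-1-en-1-yl]methanol | CC1=C(CO)C(C)(C)C[C@H](O[Si](C)(C)C(C)(C)C)C1 | intermediate
7 | [(1R,4S,6R)-4-{[tert-butyl(dimethyl)silyl]oxy}-2,2,6-trimethyl-7-oxabicyclo[4.1.0]heptan-1-yl]methanol | OC[C@@]12O[C@]1(C)C[C@@H](O[Si](C)(C)C(C)(C)C)CC2(C)C | intermediate
8 | (1S,4S,6R)-4-{[tert-butyl(dimethyl)silyl]oxy}-2,2,6-trimethyl-7-oxabicyclo[4.1.0]heptane-1-carbaldehyde | O=C[C@@]12O[C@]1(C)C[C@@H](O[Si](C)(C)C(C)(C)C)CC2(C)C | intermediate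
9 | 2-{(E)-2-[(1S,4S,6R)-4-{[tert-butyl(dimethyl)silyl]oxy}-2,2,6-trimethyl-7-oxabicyclo[4.1.0]heptan-1-yl]ethenyl}-4,4,5,5-tetramethyl-1,3,2-dioxaborolane | CC1(C)OB(/C=C/[C@@]23O[C@]2(C)C[C@@H](O[Si](C)(C)C(C)(C)C)CC3(C)C)OC1(C)C | intermediate
10 | prop-2-ynoic acid | C#CC(=O)O | starting material
11 | (2E)-2,3-dibromoprop-2-enoic acid | OC(=O)/C(Br)=C\Br | intermediate
12 | (2E)-3-methylpent-2-en-4-yn-1-ol | OC/C=C(C)/C#C | starting material
13 | (2E,6E)-2-bromo-8-hydroxy-6-methylocta-2,6-dien-4-ynoic acid | OC(=O)/C(Br)=C\C#C/C(C)=C/CO | intermediate (not isolated)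
14 | (5Z)-3-bromo-5-[(2E)-4-hydroxy-2-methylbut-2-en-1-ylidene]furan-2(5H)-one | OC/C=C(C)/C=C1C=C(Br)C(=O)O/1 | intermediate
15 | (5Z)-3-{(E)-2-[(1S,4S,6R)-4-{[tert-butyl(dimethyl)silyl]oxy}-2,2,6-trimethyl-7-oxabicyclo[4.1.0]heptan-1-yl]ethenyl}-5-[(2E)-4-hydroxy-2-methylbut-2-en-1-ylidene]furan-2(5H)-one | OC/C=C(C)/C=C1C=C(/C=C/[C@@]23O[C@]2(C)C[C@@H](O[Si](C)(C)C(C)(C)C)CC3(C)C)C(=O)O/1 | intermediate
16 | (2E,4Z)-4-{4-[(E)-2-[(1S,4S,6R)-4-{[tert-butyl(dimethyl)silyl]oxy}-2,2,6-trimethyl-7-oxabicyclo[4.1.0]heptan-1-yl]ethenyl]-5-oxofuran-2(5H)-ylidene}-3-methylbut-2-enal | O=C/C=C(C)/C=C1C=C(/C=C/[C@@]23O[C@]2(C)C[C@@H](O[Si](C)(C)C(C)(C)C)CC3(C)C)C(=O)O/1 | intermediate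
17 | (5Z)-3-{(E)-2-[(1S,4S,6R)-4-{[tert-butyl(dimethyl)silyl]oxy}-2,2,6-trimethyl-7-oxabicyclo[4.1.0]heptan-1-yl]ethenyl}-5-[(2E,4E)-5-iodo-2-methylpenta-2,4-dien-1-ylidene]furan-2(5H)-one | I/C=C/C=C(C)/C=C1C=C(/C=C/[C@@]23O[C@]2(C)C[C@@H](O[Si](C)(C)C(C)(C)C)CC3(C)C)C(=O)O/1 | intermediate
18 | (2S)-2-(chloromethyl)oxirane | ClC[C@@H]1CO1 | starting material
19 | (2S)-1-chloro-4-methylpent-4-en-2-ol | CC(=C)C[C@H](O)CCl | intermediate
20 | (2S)-2-(2-methylprop-2-en-1-yl)oxirane | CC(=C)C[C@H]1CO1 | intermediate (not isolated)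
21 | (4S)-2-methylhept-1-en-6-yn-4-ol | CC(=C)C[C@H](O)CC#C | intermediate
22 | tert-butyl{[(4S)-2-methylhept-1-en-6-yn-4-yl]oxy}diphenylsilane | CC(=C)C[C@H](O[Si](c1ccccc1)(c1ccccc1)C(C)(C)C)CC#C | intermediate
23 | [(1E,4S)-4-{[tert-butyl(diphenyl)silyl]oxy}-2,6-dimethylhepta-1,6-dien-1-yl](dimethyl)alumane | CC(=C)C[C@H](O[Si](c1ccccc1)(c1ccccc1)C(C)(C)C)C/C(C)=C/[Al](C)C | intermediate (not isolated)
24 | tert-butyl{[(1E,4S)-1-iodo-2,6-dimethylhepta-1,6-dien-4-yl]oxy}diphenylsilane | CC(=C)C[C@H](O[Si](c1ccccc1)(c1ccccc1)C(C)(C)C)C/C(C)=C/I | intermediate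
25 | tert-butyl{[(3E,6S)-4,8-dimethyl-1-(trimethylsilyl)nona-3,8-dien-1-yn-6-yl]oxy}diphenylsilane | CC(=C)C[C@H](O[Si](c1ccccc1)(c1ccccc1)C(C)(C)C)C/C(C)=C/C#C[Si](C)(C)C | intermediate
26 | (4S,6E)-4-{[tert-butyl(diphenyl)silyl]oxy}-2,6-dimethyl-9-(trimethylsilyl)non-6-en-8-yn-2-ylium | C[C+](C)C[C@H](O[Si](c1ccccc1)(c1ccccc1)C(C)(C)C)C/C(C)=C/C#C[Si](C)(C)C | intermediate (not isolated)
27 | (5R)-5-{[tert-butyl(diphenyl)silyl]oxy}-1,3,3-trimethyl-2-[(trimethylsilyl)ethynyl]cyclohexan-1-ylium (both configurations at the alkyne-bearing carbon) | C[C+]1C(C#C[Si](C)(C)C)C(C)(C)C[C@H](O[Si](c2ccccc2)(c2ccccc2)C(C)(C)C)C1 | intermediate (not isolated)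
28 | tert-butyl{[(1R)-3,5,5-trimethyl-4-[(trimethylsilyl)ethynyl]cyclohex-3-en-1-yl]oxy}diphenylsilane | CC1=C(C#C[Si](C)(C)C)C(C)(C)C[C@H](O[Si](c2ccccc2)(c2ccccc2)C(C)(C)C)C1 | intermediate
29 | (1R)-4-ethynyl-3,5,5-trimethylcyclohex-3-en-1-ol | CC1=C(C#C)C(C)(C)C[C@H](O)C1 | intermediate
30 | ethyl 3-oxobutanoate | CCOC(=O)CC(C)=O | starting material
31 | tetramethylammonium (2E)-4-ethoxy-4-oxobut-2-en-2-olate | C[N+](C)(C)C.CCOC(=O)/C=C(C)/[O-] | intermediate (not isolated)
32 | ethyl (2E)-3-{[(trifluoromethyl)sulfonyl]oxy}but-2-enoate | CCOC(=O)/C=C(C)/OS(=O)(=O)C(F)(F)F | intermediate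
33 | ethyl (2E)-5-[(4R)-4-hydroxy-2,6,6-trimethylcyclohex-1-en-1-yl]-3-methylpent-2-en-4-ynoate | CC1=C(C#C/C(C)=C/C(=O)OCC)C(C)(C)C[C@H](O)C1 | intermediate
34 | (1R)-4-[(3E)-5-hydroxy-3-methylpent-3-en-1-yn-1-yl]-3,5,5-trimethylcyclohex-3-en-1-ol | CC1=C(C#C/C(C)=C/CO)C(C)(C)C[C@H](O)C1 | intermediate
35 | (2E)-5-[(4R)-4-hydroxy-2,6,6-trimethylcyclohex-1-en-1-yl]-3-methylpent-2-en-4-ynal | CC1=C(C#C/C(C)=C/C=O)C(C)(C)C[C@H](O)C1 | intermediate
36 | (1R)-3,5,5-trimethyl-4-[(3E,5E)-3-methyl-6-(4,4,5,5-tetramethyl-1,3,2-dioxaborolan-2-yl)hexa-3,5-dien-1-yn-1-yl]cyclohex-3-en-1-ol | CC1=C(C#C/C(C)=C/C=C/B2OC(C)(C)C(C)(C)O2)C(C)(C)C[C@H](O)C1 | intermediate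
37 | (5Z)-3-{(E)-2-[(1S,4S,6R)-4-{[tert-butyl(dimethyl)silyl]oxy}-2,2,6-trimethyl-7-oxabicyclo[4.1.0]heptan-1-yl]ethenyl}-5-[(2E,4E,6E,8E)-11-[(4R)-4-hydroxy-2,6,6-trimethylcyclohex-1-en-1-yl]-2,9-dimethylundeca-2,4,6,8-tetraen-10-yn-1-ylidene]furan-2(5H)-one | CC1=C(C#C/C(C)=C/C=C/C=C/C=C(C)/C=C2C=C(/C=C/[C@@]34O[C@]3(C)C[C@@H](O[Si](C)(C)C(C)(C)C)CC4(C)C)C(=O)O/2)C(C)(C)C[C@H](O)C1 | intermediate
38 | (5Z)-3-{(E)-2-[(1S,4S,6R)-4-hydroxy-2,2,6-trimethyl-7-oxabicyclo[4.1.0]heptan-1-yl]ethenyl}-5-[(2E,4E,6E,8E)-11-[(4R)-4-hydroxy-2,6,6-trimethylcyclohex-1-en-1-yl]-2,9-dimethylundeca-2,4,6,8-tetraen-10-yn-1-ylidene]furan-2(5H)-one | CC1=C(C#C/C(C)=C/C=C/C=C/C=C(C)/C=C2C=C(/C=C/[C@@]34O[C@]3(C)C[C@@H](O)CC4(C)C)C(=O)O/2)C(C)(C)C[C@H](O)C1 | target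

Total step count: 26 steps.
Longest linear sequence: 13 steps (from 18 to 38 through steps 13–19 and 21–26); the branch from 1 has 12 steps (steps 1–7, 10–12, 25, 26).

Steps most likely to fail

Step 18 (ring closure). What may go wrong: protonation at the enyne double bond instead of the 1,1-disubstituted alkene, five-membered closure through the methyl-bearing alkene carbon, proton loss toward the ring CH2 or the methyl group without later equilibration to the conjugated alkene, and acid cleavage of the silyl ether. Fallback: the de novo ring closure is given up for this ring and the ring is taken from the chiral pool. Enol triflate 4, already in hand from step 2, would be coupled with ethynyl(trimethyl)silane under Sonogashira conditions (PdCl2(PPh3)2, CuI, Et3N, DMF, 50 °C) to give tert-butyl(dimethyl){[(1R)-3,5,5-trimethyl-4-[(trimethylsilyl)ethynyl]cyclohex-3-en-1-yl]oxy}silane F1, and Bu4NF in THF would remove both silyl groups to come back to the route at 29.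

Step 9 (tandem coupling and lactonisation). What may go wrong: 6-endo attack of the carboxylate to give the pyranone ring, a second coupling at the remaining α-bromine, and erosion of the Z geometry of the ylidene. Fallback: coupling and ring closure are separated and the ring is closed by π-acid catalysis on an isolated acid. Acid 11 would be esterified (MeOH, catalytic H2SO4) to methyl (2E)-2,3-dibromoprop-2-enoate F2, which would be coupled with 12 at the β-bromine (PdCl2(PPh3)2, CuI, Et3N, 0 °C) to give methyl (2E,6E)-2-bromo-8-hydroxy-6-methylocta-2,6-dien-4-ynoate F3. LiOH in THF/H2O, then acidification, would free acid 13, which would now be isolated and cyclised with catalytic AgNO3 in acetone in the dark (5-exo-dig anti-oxymetalation), to come back to the route at 14.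

Step 25 (union of the halves). What may go wrong: opening of the ylidenebutenolide by the aqueous base, protodeboronation of the dienylboronate, and light- or palladium-induced E/Z scrambling of the polyene. Fallback: a base-free Stille union. Aldehyde 35 would be converted with CrCl2, Bu3SnCHBr2 and LiI in DMF/THF into (1R)-3,5,5-trimethyl-4-[(3E,5E)-3-methyl-6-(tributylstannyl)hexa-3,5-dien-1-yn-1-yl]cyclohex-3-en-1-ol F4, which would be coupled with iodide 17 (Pd2(dba)3, AsPh3, NMP, 23 °C, dark) to come back to the route at 37.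

Further compounds
F1 | step 18 | tert-butyl(dimethyl){[(1R)-3,5,5-trimethyl-4-[(trimethylsilyl)ethynyl]cyclohex-3-en-1-yl]oxy}silane | CC1=C(C#C[Si](C)(C)C)C(C)(C)C[C@H](O[Si](C)(C)C(C)(C)C)C1
F2 | step 9 | methyl (2E)-2,3-dibromoprop-2-enoate | COC(=O)/C(Br)=C\Br
F3 | step 9 | methyl (2E,6E)-2-bromo-8-hydroxy-6-methylocta-2,6-dien-4-ynoate | COC(=O)/C(Br)=C\C#C/C(C)=C/CO
F4 | step 25 | (1R)-3,5,5-trimethyl-4-[(3E,5E)-3-methyl-6-(tributylstannyl)hexa-3,5-dien-1-yn-1-yl]cyclohex-3-en-1-ol | CC1=C(C#C/C(C)=C/C=C/[Sn](CCCC)(CCCC)CCCC)C(C)(C)C[C@H](O)C1
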